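## Retrosynthetic overview

1. Endgame: the C8 hydroxyl is esterified last with (S)-2-methyloxirane-2-carboxylic acid; the C13 acetate follows PMB removal; the (5E)-enol lactone comes from dehydration of a C6 hydroxybutenolide.
2. Key disconnection C4–C5: the ether oxygen bridging C1 and C4 makes C4 a ketal-level carbon of the oxolane ring (a 2-methyloxolan-2-ylium ion), and C5 is alpha to C6, which the enol lactone holds at the ketone level. An intramolecular Mukaiyama addition therefore closes the ten-membered carbocycle (nine-membered ring through the bridge oxygen), and the ring itself fixes C4.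
3. Precursor: an open-chain hydroxybutenolide–ketal, made from a furan by singlet-oxygen dearomatization; C10 by chelation-controlled MeMgBr addition; C8 by a boron aldol (C8–C9 bond) between an acetyloxolane ketal and a furan-3-carbaldehyde.
4. Building blocks: (S)-5-oxotetrahydrofuran-2-carboxylic acid (C1–C4, C10), ethyl acetoacetate plus 1,3-dichloroacetone (Feist–Benary furan: C5–C8, C11–C13), (R)-2-methylglycidol.
5. Ring order: oxolane (chiral pool) → furan → hydroxybutenolide → ten-membered ring with ether bridge (key step) → enol lactone.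

Key step: step 13

Remark: germacranolide numbering is used (ring carbons C1–C10, lactone carbons C11–C13, C14 = methyl on C10, C15 = methyl on C4); PMB = 4-methoxybenzyl, TBS = tert-butyldimethylsilyl, TES = triethylsilyl, TMS = trimethylsilyl; the ketal carbon C4 is carried as an epimer mixture because it becomes planar in step 13.

## Route

Step 1
Reactants: 1 (S)-5-oxotetrahydrofuran-2-carboxylic acid
Product: 2 (S)-N-methoxy-N-methyl-5-oxotetrahydrofuran-2-carboxamide
Conditions: MeNHOMe·HCl, EDC·HCl, N-methylmorpholine, CH2Cl2, 0 °C to rt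
Reagents that add atoms: N,O-dimethylhydroxylamine hydrochloride CNOC.Cl
Why: Carbodiimide amidation (Weinreb amide formation) of the free acid under near-neutral conditions should leave the lactone and the C1 stereocentre, which comes from the chiral pool, untouched.

Step 2
Reactants: 2 (S)-N-methoxy-N-methyl-5-oxotetrahydrofuran-2-carboxamide
Product: 3 1-[(2S)-5-hydroxy-5-methyloxolan-2-yl]ethan-1-one (lactol epimers)
Conditions: MeLi (2.1 equiv), THF, −78 °C; AcOH, −78 °C
Reagents that add atoms: methyllithium [Li]C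
Why: Weinreb ketone synthesis and lactone-to-lactol mono-addition should run side by side, because both tetrahedral lithium adducts are stable at −78 °C and each carbonyl therefore takes up one methyl group (C14 and C15).

Step 3
Reactants: 3 1-[(2S)-5-hydroxy-5-methyloxolan-2-yl]ethan-1-one
Product: 4 1-[(2S)-5-methoxy-5-methyloxolan-2-yl]ethan-1-one (ketal epimers)
Conditions: MeOH, PPTS (cat.), 0 °C to rt
Reagents that add atoms: methanol CO
Why: Acid-catalysed acetalization of the cyclic hemiketal (Fischer-glycosidation type) should mask C4 as the mixed methyl ketal, while the C10 ketone stays free in the absence of a dehydrating agent.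

Step 4
Reactants: 5 ethyl acetoacetate; 6 1,3-dichloroacetone
Product: 8 ethyl 4-(chloromethyl)-2-methylfuran-3-carboxylate, via hydroxydihydrofuran 7 (not isolated)
Conditions: pyridine, 50 °C; then TsOH (cat.), toluene, reflux
Reagents that add atoms: none
Why: Feist–Benary furan synthesis (aldol addition to the ketone carbonyl, O-alkylation, dehydration) should give the 2-methyl-3-ester-4-chloromethyl pattern with the 5-position free, as required for C5/C6, C7, C11/C13 and C12.

Step 5
Reactants: 8 ethyl 4-(chloromethyl)-2-methylfuran-3-carboxylate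
Product: 9 ethyl 4-[(4-methoxybenzyloxy)methyl]-2-methylfuran-3-carboxylate
Conditions: 4-methoxybenzyl alcohol, NaH, Bu4NI (cat.), THF, 0 °C to rt
Reagents that add atoms: 4-methoxybenzyl alcohol COc1ccc(CO)cc1
Why: Williamson ether synthesis on the reactive furylmethyl chloride should install the C13 oxygen as a PMB ether that survives the later Grignard step.

Step 6
Reactants: 9 ethyl 4-[(4-methoxybenzyloxy)methyl]-2-methylfuran-3-carboxylate
Product: 10 {4-[(4-methoxybenzyloxy)methyl]-2-methylfuran-3-yl}methanol
Conditions: iBu2AlH (2.5 equiv), CH2Cl2, −78 to 0 °C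
Reagents that add atoms: none
Why: Hydride reduction of the ester to the primary alcohol is routine and does not touch the PMB ether or the furan.

Step 7
Reactants: 10 {4-[(4-methoxybenzyloxy)methyl]-2-methylfuran-3-yl}methanol
Product: 11 4-[(4-methoxybenzyloxy)methyl]-2-methylfuran-3-carbaldehyde
Conditions: MnO2 (activated), CH2Cl2, rt
Reagents that add atoms: none
Why: MnO2 oxidation of a heteroaryl carbinol should stop cleanly at the non-enolizable aldehyde (the future C8).

Step 8
Reactants: 4 1-[(2S)-5-methoxy-5-methyloxolan-2-yl]ethan-1-one; 11 4-[(4-methoxybenzyloxy)methyl]-2-methylfuran-3-carbaldehyde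
Product: 12 (3S)-3-hydroxy-1-[(2S)-5-methoxy-5-methyloxolan-2-yl]-3-{4-[(4-methoxybenzyloxy)methyl]-2-methylfuran-3-yl}propan-1-one
Conditions: (+)-Ipc2BCl, Et3N, Et2O, −78 to 0 °C; 11, −78 to −20 °C; H2O2, MeOH, pH 7 buffer
Reagents that add atoms: none
Why: Paterson boron aldol reaction of the methyl ketone, enolized kinetically at the methyl group; the isopinocampheyl ligands are expected to direct attack to the si face of the aldehyde, the usual sense for methyl ketones with this reagent, which sets C8 as S.

Step 9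
Reactants: 12 the (3S)-aldol
Product: 13 (3S)-3-(tert-butyldimethylsilyloxy)-1-[(2S)-5-methoxy-5-methyloxolan-2-yl]-3-{4-[(4-methoxybenzyloxy)methyl]-2-methylfuran-3-yl}propan-1-one
Conditions: TBSCl, imidazole, DMAP (cat.), DMF, rt to 40 °C
Reagents that add atoms: tert-butyldimethylsilyl chloride CC(C)(C)[Si](C)(C)Cl
Why: Silyl ether formation under basic, non-Lewis-acidic conditions should protect the C8 hydroxyl without ionizing the ketal, and makes the C8 oxygen non-chelating for step 10.

Step 10
Reactants: 13 the C8 TBS ether ketone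
Product: 14 (2R,4S)-4-(tert-butyldimethylsilyloxy)-2-[(2S)-5-methoxy-5-methyloxolan-2-yl]-4-{4-[(4-methoxybenzyloxy)methyl]-2-methylfuran-3-yl}butan-2-ol
Conditions: MeMgBr (1.5 equiv), CH2Cl2/Et2O, −78 °C; aq NH4Cl
Reagents that add atoms: methylmagnesium bromide C[Mg]Br
Why: Cram-chelate Grignard addition, in which magnesium bridges the C10 carbonyl and the oxolane oxygen so that methyl adds from the face of the C1 hydrogen; with (S)-C1 this should give (R)-C10.

Step 11
Reactants: 14 the C10 tertiary alcohol
Product: 15 the C10 triethylsilyl ether of 14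
Conditions: TESOTf, 2,6-lutidine, CH2Cl2, −78 °C
Reagents that add atoms: triethylsilyl trifluoromethanesulfonate CC[Si](CC)(CC)OS(=O)(=O)C(F)(F)F
Why: Silyl triflate silylation of the hindered tertiary alcohol in the presence of a buffering base blocks the C10 oxygen, so that it cannot later close a bicyclic ketal onto C4.

Step 12
Reactants: 15 the fully protected furan
Product: 17 5-hydroxy-5-methyl-3-(PMBOCH2)-4-[(1S,3R)-1-(TBSO)-3-(TESO)-3-((2S)-5-methoxy-5-methyloxolan-2-yl)butyl]furan-2(5H)-one (C6 epimers), via furan endoperoxide 16 (not isolated)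
Conditions: O2, rose bengal (cat.), visible light, iPr2NEt, CH2Cl2, −78 °C to rt
Reagents that add atoms: dioxygen O=O
Why: Dearomatizing [4+2] photooxygenation of the furan followed by base-induced (Kornblum–DeLaMare-type) fragmentation of the endoperoxide; the only ring hydrogen is on C12, so the carbonyl must form there and the hydroxyl at the methyl-bearing C6.

Step 13
Reactants: 17 the open-chain hydroxybutenolide
Product: 20 (1S,4R,8S,10R)-1,4-epoxy-6-hydroxy-13-(PMBO)-8-(TBSO)-10-(TESO)germacr-7(11)-en-6,12-olide (C6 epimers), via bis-silyl dienol ether 18 (not isolated), via oxolanylium triflate 19 (not isolated)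
Conditions: LiN(SiMe3)2 (2.3 equiv), THF, −78 °C, then Me3SiCl; volatiles removed, CH2Cl2 (1 mM); Me3SiOTf (0.3 equiv), −78 to −40 °C; aq NaHCO3, then pH 5 buffer
Reagents that add atoms: none
Why: Base opens the pseudo-acid to the keto carboxylate and the dianion is O-silylated to 18; Me3SiOTf then removes the C4 methoxy group as Me3SiOMe, the terminal CH2 (C5) of the 2-silyloxydiene attacks the oxolanylium carbon C4 of 19, and work-up returns the C6 ketone/acid pair as the hydroxybutenolide. The closest known reaction type is the Mukaiyama addition of silyl enol ethers to ketal-derived cyclic oxocarbenium ions, including intramolecular acetal–enol silane closures of medium rings. The ten-membered carbocycle closes in a 10-exo-trig sense at C4=O+ (enol-exo for the nucleophile), which is the nine-membered ring through the bridge oxygen; the hydroxybutenolide re-forms by 5-exo-trig addition of the carboxyl group to C6. C4 is controlled by C1: the tethered C5 can only reach the face of the planar oxolanylium ion that is cis to the C1 side chain, so (S)-C1 gives (R)-C4 and both ketal epimers converge; the C6 hemiketal centre is removed in step 14. The step needs ring closure to beat oligomerization and proton loss from 19, and needs a single enol silane and a single oxocarbenium ion. High dilution, the (Z)-tetrasubstituted C7=C11 alkene and quaternary C10 (which fold the chain), the sp2 carbon C7 (the C6 ketone can enolize only toward C5) and the C10 triethylsilyl ether (no bicyclic ketal, hence no six-membered oxocarbenium ion) are meant to secure this.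

Step 14
Reactants: 20 the ring-closed hydroxybutenolide
Product: 22 (1S,4R,5E,8S,10R)-1,4-epoxy-13-(PMBO)-8-(TBSO)-10-(TESO)germacra-5,7(11)-dien-6,12-olide, via C6 mesylate 21 (not isolated)
Conditions: MsCl, Et3N, DMAP (cat.), CH2Cl2, −20 to 0 °C
Reagents that add atoms: none
Why: Dehydration of a γ-hydroxybutenolide to a γ-ylidenebutenolide by sulfonylation and elimination; the only β-hydrogens are on C5, and the nine-membered ring should allow only the cis ring alkene, which is the (5E) isomer.

Step 15
Reactants: 22 the PMB-protected enol lactone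
Product: 23 (1S,4R,5E,8S,10R)-1,4-epoxy-13-hydroxy-8-(TBSO)-10-(TESO)germacra-5,7(11)-dien-6,12-olide
Conditions: DDQ, CH2Cl2/pH 7 buffer, 0 °C to rt
Reagents that add atoms: none
Why: Oxidative cleavage of the PMB ether under neutral conditions should spare the silyl ethers, the tertiary allylic ether and the electron-poor dienyl lactone.

Step 16
Reactants: 23 the C13 alcohol
Product: 24 (1S,4R,5E,8S,10R)-13-acetoxy-1,4-epoxy-8-(TBSO)-10-(TESO)germacra-5,7(11)-dien-6,12-olide
Conditions: Ac2O, pyridine, DMAP (cat.), CH2Cl2, 0 °C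
Reagents that add atoms: acetic anhydride CC(=O)OC(C)=O
Why: Acetylation of the only free (primary) hydroxyl.

Step 17
Reactants: 24 the C13 acetate
Product: 25 (1S,4R,5E,8S,10R)-13-acetoxy-1,4-epoxy-8,10-dihydroxygermacra-5,7(11)-dien-6,12-olide
Conditions: HF·pyridine, pyridine, THF, 0 °C to rt
Reagents that add atoms: none
Why: Buffered fluoride desilylation removes both silyl ethers without base, so the acetate and the enol lactone should survive.

Step 18
Reactants: 26 (R)-2-methylglycidol
Product: 27 (S)-2-methyloxirane-2-carboxylic acid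
Conditions: RuCl3 (cat.), NaIO4, MeCN/EtOAc/H2O, 0 °C to rt
Reagents that add atoms: water O
Why: Catalytic ruthenium tetroxide oxidation of an epoxy alcohol to the glycidic acid leaves the quaternary stereocentre untouched; the descriptor changes from R to S only because the CIP priorities change.

Step 19
Reactants: 25 the 8,10-diol; 27 (S)-2-methyloxirane-2-carboxylic acid
Product: 28 CNP0142137.1, (1S,4R,5E,8S,10R)-13-acetoxy-1,4-epoxy-10-hydroxy-8-[(2S)-2-methyloxirane-2-carbonyloxy]germacra-5,7(11)-dien-6,12-olide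
Conditions: DCC, DMAP (cat.), CH2Cl2, 0 °C to rt
Reagents that add atoms: none
Why: Steglich esterification should acylate the secondary C8 hydroxyl and leave the tertiary C10 hydroxyl free; the acid has no α-hydrogen, so it cannot epimerize.

## Compound list

1 | (S)-5-oxotetrahydrofuran-2-carboxylic acid | O=C(O)[C@@H]1CCC(=O)O1 | starting material
2 | (S)-N-methoxy-N-methyl-5-oxotetrahydrofuran-2-carboxamide | CON(C)C(=O)[C@@H]1CCC(=O)O1 | intermediate
3 | 1-[(2S)-5-hydroxy-5-methyloxolan-2-yl]ethan-1-one | CC(=O)[C@@H]1CCC(C)(O)O1 | intermediate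
4 | 1-[(2S)-5-methoxy-5-methyloxolan-2-yl]ethan-1-one | CC(=O)[C@@H]1CCC(C)(OC)O1 | intermediate
5 | ethyl acetoacetate | CCOC(=O)CC(C)=O | starting material
6 | 1,3-dichloroacetone | ClCC(=O)CCl | starting material
7 | ethyl 4-(chloromethyl)-4-hydroxy-2-methyl-4,5-dihydrofuran-3-carboxylate | CCOC(=O)C1=C(C)OCC1(O)CCl | intermediate
8 | ethyl 4-(chloromethyl)-2-methylfuran-3-carboxylate | CCOC(=O)c1c(C)occ1CCl | intermediate
9 | ethyl 4-[(4-methoxybenzyloxy)methyl]-2-methylfuran-3-carboxylate | CCOC(=O)c1c(C)occ1COCc1ccc(OC)cc1 | intermediate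
10 | {4-[(4-methoxybenzyloxy)methyl]-2-methylfuran-3-yl}methanol | Cc1occ(COCc2ccc(OC)cc2)c1CO | intermediate
11 | 4-[(4-methoxybenzyloxy)methyl]-2-methylfuran-3-carbaldehyde | Cc1occ(COCc2ccc(OC)cc2)c1C=O | intermediate
12 | (3S)-aldol, C8 hydroxyl free, C10 ketone | COC1(C)CC[C@H](O1)C(=O)C[C@H](O)c1c(C)occ1COCc1ccc(OC)cc1 | intermediate
13 | C8 TBS ether of 12 | COC1(C)CC[C@H](O1)C(=O)C[C@H](O[Si](C)(C)C(C)(C)C)c1c(C)occ1COCc1ccc(OC)cc1 | intermediate
14 | (2R,4S)-tertiary alcohol (C10 R, C8 S) | COC1(C)CC[C@H](O1)[C@](C)(O)C[C@H](O[Si](C)(C)C(C)(C)C)c1c(C)occ1COCc1ccc(OC)cc1 | intermediate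
15 | C10 TES ether of 14 | COC1(C)CC[C@H](O1)[C@](C)(O[Si](CC)(CC)CC)C[C@H](O[Si](C)(C)C(C)(C)C)c1c(C)occ1COCc1ccc(OC)cc1 | intermediate
16 | furan 2,5-endoperoxide of 15 | COC1(C)CC[C@H](O1)[C@](C)(O[Si](CC)(CC)CC)C[C@H](O[Si](C)(C)C(C)(C)C)C1=C(COCc2ccc(OC)cc2)C2OOC1(C)O2 | intermediate
17 | open-chain 5-hydroxy-5-methylbutenolide (C6 pseudo-acid) | COC1(C)CC[C@H](O1)[C@](C)(O[Si](CC)(CC)CC)C[C@H](O[Si](C)(C)C(C)(C)C)C1=C(COCc2ccc(OC)cc2)C(=O)OC1(C)O | intermediate
18 | trimethylsilyl (2Z)-4-(trimethylsilyloxy)penta-2,4-dienoate (bis-silyl dienol ether of ring-opened 17) | COC1(C)CC[C@H](O1)[C@](C)(O[Si](CC)(CC)CC)C[C@H](O[Si](C)(C)C(C)(C)C)/C(C(=C)O[Si](C)(C)C)=C(\COCc1ccc(OC)cc1)C(=O)O[Si](C)(C)C | intermediate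
19 | 2-methyloxolan-2-ylium triflate from 18 | CC1=[O+][C@@H](CC1)[C@](C)(O[Si](CC)(CC)CC)C[C@H](O[Si](C)(C)C(C)(C)C)/C(C(=C)O[Si](C)(C)C)=C(\COCc1ccc(OC)cc1)C(=O)O[Si](C)(C)C.[O-]S(=O)(=O)C(F)(F)F | intermediate
20 | (1S,4R,8S,10R)-1,4-epoxy-6-hydroxy-13-(PMBO)-8-(TBSO)-10-(TESO)germacr-7(11)-en-6,12-olide | COc1ccc(COCC2=C3C(O)(C[C@@]4(C)CC[C@H](O4)[C@](C)(O[Si](CC)(CC)CC)C[C@@H]3O[Si](C)(C)C(C)(C)C)OC2=O)cc1 | intermediate
21 | C6 methanesulfonate of 20 | COc1ccc(COCC2=C3C(OS(C)(=O)=O)(C[C@@]4(C)CC[C@H](O4)[C@](C)(O[Si](CC)(CC)CC)C[C@@H]3O[Si](C)(C)C(C)(C)C)OC2=O)cc1 | intermediate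
22 | (1S,4R,5E,8S,10R)-1,4-epoxy-13-(PMBO)-8-(TBSO)-10-(TESO)germacra-5,7(11)-dien-6,12-olide | COc1ccc(COCC2=C3/C(=C\[C@@]4(C)CC[C@H](O4)[C@](C)(O[Si](CC)(CC)CC)C[C@@H]3O[Si](C)(C)C(C)(C)C)OC2=O)cc1 | intermediate
23 | 13-hydroxy analogue of 22 | OCC1=C2/C(=C\[C@@]3(C)CC[C@H](O3)[C@](C)(O[Si](CC)(CC)CC)C[C@@H]2O[Si](C)(C)C(C)(C)C)OC1=O | intermediate
24 | 13-acetoxy analogue of 22 | CC(=O)OCC1=C2/C(=C\[C@@]3(C)CC[C@H](O3)[C@](C)(O[Si](CC)(CC)CC)C[C@@H]2O[Si](C)(C)C(C)(C)C)OC1=O | intermediate
25 | (1S,4R,5E,8S,10R)-13-acetoxy-1,4-epoxy-8,10-dihydroxygermacra-5,7(11)-dien-6,12-olide | CC(=O)OCC1=C2/C(=C\[C@@]3(C)CC[C@H](O3)[C@](C)(O)C[C@@H]2O)OC1=O | intermediate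
26 | (R)-2-methylglycidol | C[C@@]1(CO)CO1 | starting material
27 | (S)-2-methyloxirane-2-carboxylic acid | C[C@@]1(C(=O)O)CO1 | intermediate
28 | CNP0142137.1 | CC(=O)OCC1=C2/C(=C\[C@@]3(C)CC[C@H](O3)[C@](C)(O)C[C@@H]2OC(=O)[C@]2(C)CO2)OC1=O | target

## Step count and risks

Total step count: 19. Longest linear sequence: 15 steps (steps 4–7, 8–17 and 19).

Steps most likely to fail:

1. Step 13. Intermolecular Mukaiyama addition (oligomerization) or proton loss from the oxolanylium ion to an enol ether may outrun closure of the nine-membered ring, and the dienol ether may be desilylated before it reacts.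

2. Step 14. Ionization of the C6 sulfonate may be followed by C4–C5 fragmentation (loss of the oxolanylium ion) instead of proton loss from C5. Fallback: no cation is made at C6; the carboxyl group of the ring-opened keto acid is activated instead. It sets out from 20. 2,4,6-Trichlorobenzoyl chloride and Et3N in toluene should give the mixed anhydride F1 of the open (Z)-keto acid, and DMAP should then induce enol lactonization (O-acylation of the C5=C6 enol), which comes back to the route at 22.

3. Step 8. Facial selectivity may be poor if the reagent control of the Ipc ligands is opposed by the 1,4-influence of the oxolane oxygen at C1. Fallback: C8 is set by 1,3-induction from C10 instead. It sets out from 14 carried as the C8 epimer mixture. Bu4NF in THF should remove the TBS group to give the diol F2. MnO2 should oxidize only the furyl carbinol to the β-hydroxy ketone F3. Narasaka–Prasad reduction (Et2BOMe, NaBH4, THF/MeOH, −78 °C) should give the syn-1,3-diol F4 with (S)-C8. Silylation of the secondary hydroxyl (TBSCl, imidazole) comes back to the route at 14 as a single isomer.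

## Further compounds

F1 | step 14 | mixed 2,4,6-trichlorobenzoic anhydride of the ring-opened keto acid of 20 | COc1ccc(COC/C(C(=O)OC(=O)c2c(Cl)cc(Cl)cc2Cl)=C2/C(=O)C[C@@]3(C)CC[C@H](O3)[C@](C)(O[Si](CC)(CC)CC)C[C@@H]2O[Si](C)(C)C(C)(C)C)cc1
F2 | step 8 | 8,10-diol (C8 epimers) from 14 | COC1(C)CC[C@H](O1)[C@](C)(O)CC(O)c1c(C)occ1COCc1ccc(OC)cc1
F3 | step 8 | C8 ketone with free C10 hydroxyl | COC1(C)CC[C@H](O1)[C@](C)(O)CC(=O)c1c(C)occ1COCc1ccc(OC)cc1
F4 | step 8 | (8S,10R)-syn-1,3-diol | COC1(C)CC[C@H](O1)[C@](C)(O)C[C@H](O)c1c(C)occ1COCc1ccc(OC)cc1
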